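## Analysis of the target

Target 17 is a saturated cyclohexane with no further ring. In the working numbering used throughout, C1 is the quaternary carbinol carrying the exocyclic C7H2–OBz, C2 is a free secondary carbinol, C3 and C4 are methylenes, C5 carries the second benzoate and C6 a free hydroxyl. The four stereocentres C2, C1, C6 and C5 are contiguous. With the face of C7 taken as the top face, the C2 and C6 hydroxyls are on top and the C1 hydroxyl and the C5 benzoate are below, which is 1S,2R,5R,6S in this numbering. The oxygens on C1, C6 and C5 therefore alternate (trans, trans), and the C2 oxygen is trans to the C1 oxygen. The two benzoates are base-labile and can migrate to a neighbouring free hydroxyl (C5 to C6, C7 to C1 or C2), so all basic operations have to precede acylation. The difficulty lies in telling five oxygens on seven carbons apart, in building the tetrasubstituted C1 between two secondary carbinols, and in reaching one enantiomer. The strategy rests on the trans,trans triad O–C1–C6–C5–O, which is what two successive SN2 displacements, at C6 and then at C5, leave behind when they start from a C1–C6 epoxide with a C5 oxygen on the opposite face. That precursor has the C2 and C5 oxygens across the ring, which is the pattern an endoperoxide of cyclohexa-1,3-diene 1 delivers.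

## Retrosynthetic reasoning

**17 to 16 and 14 (C7 O–acyl bond).** The primary C7 ester is cut first. In tetraol 16 the other free hydroxyls are tertiary (C1) or secondary and next to C1 (C2, C6), so benzoyl chloride 14 should select C7. Placing this last keeps the most exposed ester out of every earlier step.

**16 to 15 (two O–benzyl bonds).** The C2 and C7 oxygens are masked by the same group and released together by hydrogenolysis, which leaves the C5 benzoate of 15 alone. One protecting group thus covers two positions through the whole route.

**15 to 13 and 14 (C5 O–acyl bond).** In triol 13 only C5–OH and C6–OH are acylable, and C6 is flanked by the quaternary C1 and by C5. Acylating while C2 is still benzylated removes C2 from the competition.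

**13 to 11 through 12 (C5–O and C6–O bonds).** The C5–O bond of 13 is cut back to the C5–C6 epoxide 12. The C6–O bond of 12 is then cut, with its oxygen returned to C5 and the C1 oxygen closed onto C6, which gives the C1–C6 epoxide 11. The disconnection is made here because both inversions are dictated by the SN2 mechanism, so C5 and C6 are set without a reagent-controlled step. The forward reaction has to open 12 at C5 faster than anything opens at C6.

**11 to 10 to 9 (O–Si bond, then the two epoxide C–O bonds).** The C5 oxygen stays silylated during epoxidation so that it cannot direct a peracid to its own face. In alkene 9 both allylic ethers are on top, so the peracid should add from below, which is the face the C1 oxygen needs.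

**9 to 7 and 8 (two O–benzyl bonds).** Both hydroxyls of diol 7 are alkylated in one operation, each by one equivalent of benzyl bromide 8. This is done after the ketone has been reduced, so that no base-sensitive enone is exposed to alkoxide.

**7 to 6 (C2–H bond).** The C2 carbinol comes from 1,2-reduction of enone 6. The forward reaction must place the new hydroxyl cis to the C5 silyloxy group.

**6 to 4 and 5 (C1–C7 bond).** This is the only C–C bond to be made. The α-carbon of enone 4 becomes nucleophilic under amine catalysis and takes up formaldehyde 5 directly as the hydroxymethyl group.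

**4 to 3 to 2 to 1 (O–Si bond, the O–O bond, two C–O bonds).** Hydroxy enone 3 is the base-induced fragmentation product of the meso endoperoxide 2. A chiral amine that chooses between the two enantiotopic bridgehead hydrogens sets C5, the only stereocentre in the route fixed by a reagent. Endoperoxide 2 is the photooxygenation adduct of diene 1.

## Alternatives that were turned down

Alternative 1: The C2–O bond is disconnected to a Cs-symmetric dienylmethanol A1, reached by Birch reduction of a benzoic acid derivative, oxygenation at the bis-allylic carbon and reduction of the carboxyl. In the forward key step the C7 hydroxyl takes up carbon dioxide, and the carbonate so formed is delivered, together with iodine from N-iodosuccinimide and under a chiral Brønsted-base organocatalyst, across one of the two enantiotopic alkenes. This makes the C2–O bond and the cis-fused six-membered carbonate A2, with iodine at C3.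
- For: C7 and the quaternary C1 are present from the start, and one catalytic step fixes C1 and C2, with the C7/C2 cis relation enforced by the tether. On these two points it is stronger than the chosen route, which needs a separate hydroxymethylation and a separate reduction.
- Against: A1 has a leaving group on a bis-allylic carbon and can aromatise by 1,4-elimination. Enantiotopic-alkene selection at a quaternary dienyl carbinol is not an established use of iodocarbonation. A2 still lacks the C6/C5 trans-dioxygenation, so after deiodination it needs a face-selective epoxidation and a regioselective opening at C5, which is the same regiochemical problem without the mechanistic relay.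
- Comparison: the step count is not lower. The chosen route instead creates the C1/C6/C5 triad by two enforced inversions.

Alternative 2: The C5–O bond is traced to a C5–H bond of the meso hydrosilyl ether A3, in which an acetonide locks the C2 and C6 oxygens diaxial and the C1 oxygen axial on the other face. In the forward key step [Ir(cod)OMe]2 with a chiral bipyridine-type ligand inserts the silicon into the axial C5–H bond that is 1,3-syn to the C1 oxygen, which closes oxasilolane A4. Oxidation of the C–Si bond with retention would then give the C5 hydroxyl.
- For: it is the shortest plan. The C7 benzoate is already in place and the C5 configuration follows from the geometry of the tether, so no epoxide regiochemistry arises. On step economy and on C5 control it is stronger than the chosen route.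
- Against: the absolute configuration depends on a catalyst distinguishing the C5 and C3 methylenes, which differ only by the mirror plane. Enantioselective silylation of an unactivated secondary C–H bond from a tertiary silyl ether is not established, and the temperatures such insertions need work against selectivity. The C7 benzoate would also have to survive the basic peroxide oxidation.
- Comparison: the chosen route is longer, but its enantioselective step and its key step belong to known reaction classes.

Alternative 3: The C1–C7 bond is disconnected to ketone A5, which comes from a C2-symmetric all-trans tetrol whose two central hydroxyls are homotopic. In the forward key step dimethylsulfonium methylide attacks C1 along the axial direction and the betaine collapses to spiro-epoxide A6, in which C7 sits on the face of the C2 and C6 benzyloxy groups. A carboxylate could then open A6 at C7 and deliver the C7 benzoate and the C1 hydroxyl together.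
- For: on the C7/C1 functionalisation it is stronger than the chosen route, which needs a late selective acylation of the primary hydroxyl.
- Against: A5 is a β-benzyloxy ketone with two epimerisable α-alkoxy centres, so the basic ylide can cause enolisation and loss of the C5 benzyloxy group. Axial attack between two equatorial α-alkoxy groups is not assured. The three benzyl ethers cannot be told apart, so the C5 benzoate would have to be placed by selective acylation among three secondary hydroxyls. The enantiopure tetrol also costs several steps.
- Comparison: the chosen route distinguishes C5 from C2 by construction, because the C5 and C6 hydroxyls appear only in the key step while C2 is still benzylated.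

Key step: step 9

Assumption: the quinidine-derived 6'-hydroxy cinchona catalyst is taken to give the (S)-enone 3; if the sense is the reverse, its quinine-derived pseudoenantiomer is used and nothing else changes.

Remark on descriptors: the CIP descriptor at C1 switches between R and S along the route only because benzylation changes the priority of C2 against C6. The geometry at C1 does not change after step 7.

## Route

Step 1
Reactants: 1 cyclohexa-1,3-diene
Product: 2 2,3-dioxabicyclo[2.2.2]oct-5-ene (meso endoperoxide)
Conditions: O2, tetraphenylporphyrin (cat.), visible light, CH2Cl2, 0 °C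
Reagents that add atoms: oxygen, O=O
Why: [4+2] cycloaddition of singlet oxygen to the ring-locked s-cis diene; the two new C–O bonds are necessarily cis.

Step 2
Reactants: 2 2,3-dioxabicyclo[2.2.2]oct-5-ene
Product: 3 (4S)-4-hydroxycyclohex-2-en-1-one
Conditions: 9-O-acetylcupreidine (10 mol %), CH2Cl2, 23 °C; used crude
Reagents that add atoms: none
Why: Catalytic asymmetric Kornblum–DeLaMare rearrangement: the chiral amine removes one of the two enantiotopic bridgehead hydrogens, the O–O bond breaks, that carbon becomes the carbonyl (future C2) and the other becomes the (S)-carbinol (future C5). This is the only stereocentre set by a reagent; all later ones are relayed from it.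

Step 3
Reactants: 3 (4S)-4-hydroxycyclohex-2-en-1-one
Product: 4 (4S)-4-[(tert-butyldimethylsilyl)oxy]cyclohex-2-en-1-one
Conditions: TBSCl, imidazole, CH2Cl2, 0 °C to 23 °C
Reagents that add atoms: tert-butyldimethylsilyl chloride, CC(C)(C)[Si](C)(C)Cl
Why: Imidazole-mediated silylation of the secondary allylic hydroxyl; the silyl ether stops base-induced isomerisation of the γ-hydroxy enone, later biases both faces of the ring and keeps the C5 oxygen from directing the epoxidation.

Step 4
Reactants: 4 (4S)-4-[(tert-butyldimethylsilyl)oxy]cyclohex-2-en-1-one; 5 formaldehyde
Product: 6 (4S)-4-[(tert-butyldimethylsilyl)oxy]-2-(hydroxymethyl)cyclohex-2-en-1-one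
Conditions: aq. formaldehyde, DMAP (0.3 equiv), THF/H2O, 23 °C
Reagents that add atoms: none
Why: Morita–Baylis–Hillman reaction: DMAP adds to the β-carbon (C6), the ammonium enolate attacks formaldehyde through the α-carbon (C1) and E1cB loss of DMAP restores the enone, forming the C1–C7 bond. The C5 stereocentre is not involved.

Step 5
Reactants: 6 (4S)-4-[(tert-butyldimethylsilyl)oxy]-2-(hydroxymethyl)cyclohex-2-en-1-one
Product: 7 (1R,4S)-4-[(tert-butyldimethylsilyl)oxy]-2-(hydroxymethyl)cyclohex-2-en-1-ol (1,4-cis)
Conditions: NaBH4, CeCl3·7H2O, MeOH, −78 °C
Reagents that add atoms: none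
Why: Luche 1,2-reduction. In the reactive half-chair the C5 silyloxy group is expected to be pseudoaxial, and axial hydride attack then comes from the opposite face, placing the new C2 hydroxyl cis to the C5 oxygen; the free primary hydroxyl is tolerated.

Step 6
Reactants: 7 (1R,4S)-4-[(tert-butyldimethylsilyl)oxy]-2-(hydroxymethyl)cyclohex-2-en-1-ol; 8 benzyl bromide
Product: 9 tert-butyl{[(1S,4R)-4-(benzyloxy)-3-[(benzyloxy)methyl]cyclohex-2-en-1-yl]oxy}dimethylsilane
Conditions: NaH (2.5 equiv), BnBr (2.4 equiv), Bu4NI (cat.), THF/DMF, 0 °C to 23 °C
Reagents that add atoms: benzyl bromide (second equivalent), BrCc1ccccc1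
Why: Double Williamson etherification: the primary C7 alkoxide and the secondary allylic C2 alkoxide of 7 each take up one equivalent of benzyl bromide in one operation, and no stereocentre is touched. Bromide 8 and Bu4NI are present before NaH is added, so each alkoxide is alkylated as it forms and the secondary silyl ether is given no time to migrate; C7–O is trans to C5 across the alkene and cannot receive the silyl group at all.

Step 7
Reactants: 9 tert-butyl{[(1S,4R)-4-(benzyloxy)-3-[(benzyloxy)methyl]cyclohex-2-en-1-yl]oxy}dimethylsilane
Product: 10 tert-butyl{[(1R,2S,5R,6S)-5-(benzyloxy)-6-[(benzyloxy)methyl]-7-oxabicyclo[4.1.0]heptan-2-yl]oxy}dimethylsilane (epoxide on the bottom face)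
Conditions: mCPBA, NaHCO3, CH2Cl2, 0 °C to 23 °C
Reagents that add atoms: 3-chloroperbenzoic acid, OOC(=O)c1cccc(Cl)c1
Why: Prilezhaev epoxidation of the trisubstituted C1=C6 alkene. A(1,2) strain with the C1 substituent holds the C2 benzyloxy group pseudoaxial on the top face, the C5 silyloxy group is on the same face and no free hydroxyl is present to direct the peracid, so oxygen should arrive from below; this sets C1 for good and C6 provisionally.

Step 8
Reactants: 10 tert-butyl{[(1R,2S,5R,6S)-5-(benzyloxy)-6-[(benzyloxy)methyl]-7-oxabicyclo[4.1.0]heptan-2-yl]oxy}dimethylsilane
Product: 11 (1R,2S,5R,6S)-5-(benzyloxy)-6-[(benzyloxy)methyl]-7-oxabicyclo[4.1.0]heptan-2-ol (C5 hydroxyl anti to the C1–C6 epoxide)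
Conditions: Bu4NF, AcOH (1:1), THF, 23 °C
Reagents that add atoms: none
Why: Fluoride cleavage of the Si–O bond; the acetic acid buffer keeps the freed C5 oxygen protonated, so the epoxide does not migrate before the next step.

Step 9
Reactants: 11 (1R,2S,5R,6S)-5-(benzyloxy)-6-[(benzyloxy)methyl]-7-oxabicyclo[4.1.0]heptan-2-ol
Product: 13 (1R,2S,3R,6R)-6-(benzyloxy)-1-[(benzyloxy)methyl]cyclohexane-1,2,3-triol, via rearranged C5–C6 epoxide 12 (not isolated)
Conditions: NaOH (0.5 M aq.), t-BuOH, 75 °C
Reagents that add atoms: water, O
Why: Hydroxide deprotonates the C5 hydroxyl of 11, and the alkoxide, anti to the C1–C6 epoxide, attacks C6 from the top face (Payne rearrangement), so the oxirane moves to C5–C6 on the top face and the old epoxide oxygen becomes the bottom-face tertiary C1 alkoxide of 12. Hydroxide then opens 12 at C5 from the bottom face, leaving the former C5 oxygen on C6 and giving the all-trans triol 13. The closest known reaction type is base-mediated epoxide migration in trans-2,3-epoxycyclohexanols and anhydro-cyclitols with in situ hydrolysis of the migrated oxirane. No ring persists: the only closure is the transient oxirane of 12, formed 3-exo-tet and reopened in the same flask. C6 is inverted by backside attack of the C5 oxygen and C5 by backside attack of hydroxide, both fixed by the SN2 geometry, while C1 keeps its oxygen and configuration and C2 is a spectator. The step needs opening of 12 at C5 to outrun both opening of 12 at C6 and direct opening of 11 at C6, a Curtin–Hammett situation over the 11/12 equilibrium. C6 lies between the fully substituted C1 and an oxygenated C5 and C1 itself is tertiary, whereas C5 of 12 has a methylene on its far side and is remote from the C1–O dipole, as in the usual distal opening of 2,3-epoxy alcohols. The benzyl ethers at C2 and C7 are inert to hot aqueous base and stop those oxygens from starting epoxide migrations of their own.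

Step 10
Reactants: 13 (1R,2S,3R,6R)-6-(benzyloxy)-1-[(benzyloxy)methyl]cyclohexane-1,2,3-triol; 14 benzoyl chloride
Product: 15 (1R,2S,3R,4R)-4-(benzyloxy)-3-[(benzyloxy)methyl]-2,3-dihydroxycyclohexyl benzoate (C5 benzoate)
Conditions: BzCl (1.05 equiv), pyridine, CH2Cl2, −40 °C to 0 °C
Reagents that add atoms: none
Why: Acyl transfer to the less hindered secondary hydroxyl: C6–OH lies between the quaternary C1 and C5, the C1 hydroxyl is tertiary and C2 is still benzylated, so C5–OH should react first.

Step 11
Reactants: 15 (1R,2S,3R,4R)-4-(benzyloxy)-3-[(benzyloxy)methyl]-2,3-dihydroxycyclohexyl benzoate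
Product: 16 (1R,2S,3S,4R)-2,3,4-trihydroxy-3-(hydroxymethyl)cyclohexyl benzoate
Conditions: H2 (1 atm), Pd(OH)2/C, EtOAc/MeOH, 23 °C
Reagents that add atoms: none
Why: Hydrogenolysis of both benzyl ethers over Pd(OH)2/C under neutral conditions, which neither cleave nor move the benzoate and touch no stereocentre.

Step 12
Reactants: 16 (1R,2S,3S,4R)-2,3,4-trihydroxy-3-(hydroxymethyl)cyclohexyl benzoate; 14 benzoyl chloride
Product: 17 [(1S,2S,3R,6R)-3-(benzoyloxy)-1,2,6-trihydroxycyclohexyl]methyl benzoate (target)
Conditions: BzCl (1.1 equiv), 2,4,6-collidine, CH2Cl2, −78 °C to −20 °C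
Reagents that add atoms: none
Why: Selective acylation of the primary C7 hydroxyl at low temperature with a hindered pyridine base; the other free hydroxyls are tertiary (C1) or secondary and adjacent to the quaternary C1 (C2, C6).

## Compound list

1 | cyclohexa-1,3-diene | C1=CC=CCC1 | starting material
2 | 2,3-dioxabicyclo[2.2.2]oct-5-ene (meso) | C1=C[C@@H]2CC[C@H]1OO2 | intermediate
3 | (4S)-4-hydroxycyclohex-2-en-1-one | O=C1C=C[C@@H](O)CC1 | intermediate
4 | (4S)-4-[(tert-butyldimethylsilyl)oxy]cyclohex-2-en-1-one | O=C1C=C[C@@H](O[Si](C)(C)C(C)(C)C)CC1 | intermediate
5 | formaldehyde | C=O | starting material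
6 | (4S)-4-[(tert-butyldimethylsilyl)oxy]-2-(hydroxymethyl)cyclohex-2-en-1-one | O=C1C(CO)=C[C@@H](O[Si](C)(C)C(C)(C)C)CC1 | intermediate
7 | (1R,4S)-4-[(tert-butyldimethylsilyl)oxy]-2-(hydroxymethyl)cyclohex-2-en-1-ol | OCC1=C[C@@H](O[Si](C)(C)C(C)(C)C)CC[C@H]1O | intermediate
8 | benzyl bromide | BrCc1ccccc1 | starting material
9 | tert-butyl{[(1S,4R)-4-(benzyloxy)-3-[(benzyloxy)methyl]cyclohex-2-en-1-yl]oxy}dimethylsilane | c1ccccc1COCC1=C[C@@H](O[Si](C)(C)C(C)(C)C)CC[C@H]1OCc1ccccc1 | intermediate
10 | tert-butyl{[(1R,2S,5R,6S)-5-(benzyloxy)-6-[(benzyloxy)methyl]-7-oxabicyclo[4.1.0]heptan-2-yl]oxy}dimethylsilane | c1ccccc1COC[C@]1(O2)[C@H](OCc3ccccc3)CC[C@H](O[Si](C)(C)C(C)(C)C)[C@H]12 | intermediate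
11 | (1R,2S,5R,6S)-5-(benzyloxy)-6-[(benzyloxy)methyl]-7-oxabicyclo[4.1.0]heptan-2-ol | c1ccccc1COC[C@]1(O2)[C@H](OCc3ccccc3)CC[C@H](O)[C@H]12 | intermediate
12 | (1S,2S,3R,6S)-3-(benzyloxy)-2-[(benzyloxy)methyl]-7-oxabicyclo[4.1.0]heptan-2-ol (not isolated) | c1ccccc1COC[C@]1(O)[C@H](OCc2ccccc2)CC[C@@H]2O[C@H]12 | intermediate
13 | (1R,2S,3R,6R)-6-(benzyloxy)-1-[(benzyloxy)methyl]cyclohexane-1,2,3-triol | c1ccccc1COC[C@]1(O)[C@H](OCc2ccccc2)CC[C@@H](O)[C@@H]1O | intermediate
14 | benzoyl chloride | O=C(Cl)c1ccccc1 | starting material
15 | (1R,2S,3R,4R)-4-(benzyloxy)-3-[(benzyloxy)methyl]-2,3-dihydroxycyclohexyl benzoate | c1ccccc1COC[C@]1(O)[C@H](OCc2ccccc2)CC[C@@H](OC(=O)c2ccccc2)[C@@H]1O | intermediate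
16 | (1R,2S,3S,4R)-2,3,4-trihydroxy-3-(hydroxymethyl)cyclohexyl benzoate | OC[C@]1(O)[C@H](O)CC[C@@H](OC(=O)c2ccccc2)[C@@H]1O | intermediate
17 | [(1S,2S,3R,6R)-3-(benzoyloxy)-1,2,6-trihydroxycyclohexyl]methyl benzoate | O=C(OC[C@]1(O)[C@H](O)CC[C@@H](OC(=O)c2ccccc2)[C@@H]1O)c1ccccc1 | target

## Step count and least certain steps

Total: 12 steps. Longest linear sequence: 12 steps, from 1 to 17; compounds 5, 8 and 14 enter as single-step reagents.

**Step 9 (key step).** The most likely failure is loss of regiocontrol in the opening. Hydroxide may attack C6, either of 12 through the other half-chair or of 11 directly, because the Payne equilibrium probably favours the more substituted epoxide 11. The diaxial trajectory at C5 also runs past the syn-axial C1 oxygen, which may slow it. Either leak would give diastereomeric triols.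

The fallback sets out from 9 and returns at 13. It makes 12 irreversibly and opens it under conditions in which the epoxide cannot migrate. Alkene 9 is dihydroxylated from the bottom face (OsO4 cat., N-methylmorpholine N-oxide, acetone/H2O) to (1R,2R,3S,6R)-6-(benzyloxy)-1-[(benzyloxy)methyl]-3-[(tert-butyldimethylsilyl)oxy]cyclohexane-1,2-diol F1. Its only secondary hydroxyl, at C6, is then converted (MsCl, Et3N, CH2Cl2) into the C6 methanesulfonate F2. Bu4NF in THF at 0 °C releases the top-face C5 alkoxide, which displaces the bottom-face C6 sulfonate with inversion and closes epoxide 12. Finally 12 is hydrolysed with dilute HClO4 in THF/H2O; under acid the C1–O dipole disfavours attack at C6, so water should open at C5 and give 13.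

**Step 4.** The amine catalyst may add only slowly to C6 because the neighbouring C5 silyloxy group crowds the β-carbon, and slow conversion leaves time for base-induced isomerisation of the γ-silyloxy enone.

The fallback sets out from 4 and returns at 6. It replaces the organocatalytic C–C bond formation by a cross-coupling. α-Iodination (I2, pyridine, CH2Cl2) gives (4S)-4-[(tert-butyldimethylsilyl)oxy]-2-iodocyclohex-2-en-1-one F3, and Stille coupling of this iodide with (tributylstannyl)methanol (Pd(PPh3)4, zerovalent palladium, dioxane, 80 °C) then gives 6.

**Step 2.** The catalyst may discriminate poorly between the enantiotopic bridgehead hydrogens of the compact bicyclic peroxide, and the amine may isomerise 3 onward to the achiral 1,4-diketone.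

The fallback sets out from 2 and returns at 4. It moves the desymmetrisation to an enzyme. Thiourea in MeOH reduces the O–O bond to cis-cyclohex-2-ene-1,4-diol F4. Lipase-mediated desymmetrisation then gives (1R,4S)-4-hydroxycyclohex-2-en-1-yl acetate F5; acetylation of the diol with vinyl acetate and hydrolysis of its diacetate give opposite enantiomers, and the mode that leaves the free hydroxyl on the (S)-carbon is used. Silylation (TBSCl, imidazole) gives (1R,4S)-4-[(tert-butyldimethylsilyl)oxy]cyclohex-2-en-1-yl acetate F6, methanolysis (K2CO3, MeOH) gives (1R,4S)-4-[(tert-butyldimethylsilyl)oxy]cyclohex-2-en-1-ol F7, and allylic oxidation with MnO2 in CH2Cl2 gives 4.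

**Step 5.** Facial selectivity in hydride delivery may be poor if the conformer with a pseudoequatorial silyloxy group reacts, which would give the 1,4-trans alcohol.

The fallback sets out from 6 and returns at 7. It replaces substrate control by reagent control: Corey–Bakshi–Shibata reduction with the (S)-configured 2-methyl oxazaborolidine and BH3·SMe2, with one extra equivalent of borane for the free hydroxyl. Taking the substituted alkenyl arm as the large group, this catalyst should deliver hydride to the bottom face of C2.

**Step 12.** Acylation may also occur at the C2 or C6 hydroxyl, and the benzoyl group may migrate under the basic conditions.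

The fallback sets out from 16 and returns at 17. It replaces the chemical acyl donor by an enzyme: Candida antarctica lipase B with vinyl benzoate in THF, which is expected to acylate only the primary hydroxyl under neutral conditions.

## Further compounds

F1 | step 9 | (1R,2R,3S,6R)-6-(benzyloxy)-1-[(benzyloxy)methyl]-3-[(tert-butyldimethylsilyl)oxy]cyclohexane-1,2-diol | c1ccccc1COC[C@]1(O)[C@H](OCc2ccccc2)CC[C@H](O[Si](C)(C)C(C)(C)C)[C@H]1O
F2 | step 9 | C6 methanesulfonate of F1 (3-(benzyloxy)-2-[(benzyloxy)methyl]-6-[(tert-butyldimethylsilyl)oxy]-2-hydroxycyclohexyl methanesulfonate, configuration as in F1) | c1ccccc1COC[C@]1(O)[C@H](OCc2ccccc2)CC[C@H](O[Si](C)(C)C(C)(C)C)[C@H]1OS(C)(=O)=O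
F3 | step 4 | (4S)-4-[(tert-butyldimethylsilyl)oxy]-2-iodocyclohex-2-en-1-one | O=C1C(I)=C[C@@H](O[Si](C)(C)C(C)(C)C)CC1
F4 | step 2 | cis-cyclohex-2-ene-1,4-diol (meso) | C1=C[C@@H](O)CC[C@H]1O
F5 | step 2 | (1R,4S)-4-hydroxycyclohex-2-en-1-yl acetate | C1=C[C@@H](O)CC[C@H]1OC(C)=O
F6 | step 2 | (1R,4S)-4-[(tert-butyldimethylsilyl)oxy]cyclohex-2-en-1-yl acetate | C1=C[C@@H](O[Si](C)(C)C(C)(C)C)CC[C@H]1OC(C)=O
F7 | step 2 | (1R,4S)-4-[(tert-butyldimethylsilyl)oxy]cyclohex-2-en-1-ol | C1=C[C@@H](O[Si](C)(C)C(C)(C)C)CC[C@H]1O
F0 | step 5 | none | none
F0 | step 12 | none | none
A1 | alternative 1 | [1-(methoxymethoxy)cyclohexa-2,5-dien-1-yl]methanol | OCC1(OCOC)C=CCC=C1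
A2 | alternative 1 | cis-fused six-membered carbonate spanning the C7 and C2 oxygens, with iodine on C3 and the C5=C6 alkene kept | O=C1OC[C@]2(OCOC)[C@H](O1)[C@@H](I)CC=C2
A3 | alternative 2 | meso C2,C6-acetonide of the C7 benzoate carrying a diethylhydrosilyl ether on the C1 oxygen | O=C(OC[C@]1(O[SiH](CC)CC)[C@H]2CCC[C@@H]1OC(C)(C)O2)c1ccccc1
A4 | alternative 2 | diethyl oxasilolane linking the C1 oxygen to C5 on the acetonide benzoate | O=C(OC[C@@]12[C@H]3CC[C@@H]([Si](CC)(CC)O1)[C@@H]2OC(C)(C)O3)c1ccccc1
A5 | alternative 3 | 2,3,6-tris(benzyloxy)cyclohexan-1-one (2,6-cis, 2,3-trans) | O=C1[C@H](OCc2ccccc2)CC[C@@H](OCc2ccccc2)[C@@H]1OCc1ccccc1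
A6 | alternative 3 | C1 spiro-oxirane whose CH2 lies on the face of the C2 and C6 benzyl ethers | C1O[C@]12[C@H](OCc3ccccc3)CC[C@@H](OCc3ccccc3)[C@@H]2OCc2ccccc2
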